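The plan treats the bromo-oxane ring (O, C7–C11; gem-dimethyl C11, bromine on C10) as an oxolane in disguise: shifting the ring oxygen from C10 to C11 converts a 2,5-disubstituted oxolane with an exocyclic tertiary carbinol into the six-membered ether. The key step exploits this 1,2-relationship of ring oxygen (on C10) and carbinol carbon (C11): activating the C11 hydroxyl lets the oxygen bond to C11, and bromide opens the resulting bicyclic oxonium ion at C10 with inversion, so one operation makes O–C11 and C10–Br, breaks O–C10 and sets (10S). The precursor is the cis oxolane from (S)-linalool, whose carbinol carbon is C7, with a pivaloyloxymethyl group (future C6) replacing the vinyl group.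

Key step: step 4

Remark on locants: C1–C11 are the chain atoms of the target (C1=C2 vinyl, C3 carbinol, C6 CHBr, C7 and C11 the ring carbons on oxygen, C10 the ring CHBr). In the linalool that becomes the ring, its own C3, C6 and C7 are C7, C10 and C11.

Assumption: the L-fructose-derived enantiomer of the Shi ketone (accessible from L-sorbose) is taken as an available catalyst. It is required because the common D-fructose-derived ketone should epoxidise the other face, giving the (6R) epoxide and in the end the wrong C10 bromide.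

Step 1
Reactants: 1 (S)-linalool; 2 potassium peroxymonosulfate (KHSO5)
Product: 4 cis-furanoid linalool oxide (2-[(2R,5S)-5-ethenyl-5-methyloxolan-2-yl]propan-2-ol), via (3S,6S)-6,7-epoxylinalool 3 (not isolated)
Conditions: L-fructose-derived Shi ketone (1,2:4,5-di-O-isopropylidene-β-L-erythro-2,3-hexodiulo-2,6-pyranose, 0.3 equiv), KHSO5, K2CO3, n-Bu4NHSO4, MeCN/CH2(OMe)2, aq. Na2B4O7 buffer, 0 °C; crude 3 taken on, then camphorsulfonic acid (cat.), CH2Cl2, 0 °C
Reagents that add atoms: potassium peroxymonosulfate, [K+].[O-]S(=O)(=O)OO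
Why: Shi epoxidation is selective for the electron-rich trisubstituted alkene (C6=C7 of linalool, C10=C11 of the target) and its facial sense is set by the catalyst, the L-fructose-derived ketone being the enantiomer that should give the (6S) epoxide, after which acid-catalysed 5-exo-tet attack of the tertiary hydroxyl inverts that carbon and sets the (10R) oxolane centre cis to the vinyl group (the 6-endo oxane isomer, expected as the minor product, is removed by chromatography).

Step 2
Reactants: 4 cis-furanoid linalool oxide; 5 ozone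
Product: 8 [(2S,5R)-5-(2-hydroxypropan-2-yl)-2-methyloxolan-2-yl]methanol, via ozonide 6 (not isolated), via aldehyde 7 (not isolated)
Conditions: O3, CH2Cl2, −78 °C; then NaBH4, MeOH, −78 °C to rt
Reagents that add atoms: ozone, [O-][O+]=O
Why: Ozonolysis with reductive NaBH4 work-up cuts the only alkene down to a hydroxymethyl group on C7 (the future C6) without touching either stereocentre.

Step 3
Reactants: 8 [(2S,5R)-5-(2-hydroxypropan-2-yl)-2-methyloxolan-2-yl]methanol; 9 pivaloyl chloride
Product: 10 [(2S,5R)-5-(2-hydroxypropan-2-yl)-2-methyloxolan-2-yl]methyl 2,2-dimethylpropanoate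
Conditions: t-BuCOCl (1.1 equiv), pyridine, 4-(dimethylamino)pyridine (cat.), CH2Cl2, 0 °C
Reagents that add atoms: pivaloyl chloride, CC(C)(C)C(=O)Cl
Why: Acylation with the bulky acid chloride should take place only at the primary hydroxyl and leave the tertiary C11 carbinol free (selective esterification), and the electron-withdrawing ester later keeps the C7–O bond from ionising.

Step 4
Reactants: 10 [(2S,5R)-5-(2-hydroxypropan-2-yl)-2-methyloxolan-2-yl]methyl 2,2-dimethylpropanoate; 11 tetrabutylammonium bromide
Product: 14 [(2S,5S)-5-bromo-2,6,6-trimethyloxan-2-yl]methyl 2,2-dimethylpropanoate, via tertiary triflate 12 (not isolated), via bicyclic oxonium triflate 13 (not isolated)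
Conditions: (CF3SO2)2O, 2,6-di-tert-butyl-4-methylpyridine, CH2Cl2, −78 °C; then n-Bu4NBr, −78 to 0 °C
Reagents that add atoms: tetrabutylammonium bromide, CCCC[N+](CCCC)(CCCC)CCCC.[Br-]
Why: Proposed new method: triflation of the C11 tertiary hydroxyl creates a leaving group that departs with help from the antiperiplanar lone pair of the ring oxygen, giving a 1-oxoniabicyclo[3.1.0]hexane, and bromide then opens the three-membered ring at C10 by SN2 attack, which breaks O–C10 and leaves the oxane. The closest known reaction type is the ring expansion of tetrahydrofurfuryl sulfonates and carbinols to 3-oxygenated oxanes through the same bicyclic oxonium ions, ended there by acetate or water, whereas here the ionising carbon is tertiary and the terminating nucleophile is bromide. The six-membered ring is closed not by a direct 6-endo attack but by the 3-exo-tet bonding of the ring oxygen to C11 followed by scission of the endocyclic O–C10 bond. The one new stereocentre, C10, is controlled by the existing (10R) C–O centre from the epoxidation, because bromide must enter anti to the departing oxygen, so that (10R)-O becomes (10S)-Br cis to the C6 carbon while C7 is untouched. The step needs opening at C10 and not at C11 or C7: bromide returning to tertiary C11 gives only a labile tertiary bromide that should re-ionise through the same oxonium ion, the secondary oxane bromide is stable under the conditions, and the pivaloyloxymethyl group on C7 disfavours C7–O heterolysis. Low temperature and the hindered, non-nucleophilic pyridine base are meant to suppress E1 loss of a proton to an isopropenyl oxolane.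

Step 5
Reactants: 14 [(2S,5S)-5-bromo-2,6,6-trimethyloxan-2-yl]methyl 2,2-dimethylpropanoate
Product: 15 [(2S,5S)-5-bromo-2,6,6-trimethyloxan-2-yl]methanol
Conditions: i-Bu2AlH (2.2 equiv), CH2Cl2, −78 °C; aq. KNaC4H4O6
Reagents that add atoms: none
Why: Reduction of the ester with i-Bu2AlH at low temperature removes the pivalate without the basic conditions that could eliminate HBr across C9–C10 (reductive ester cleavage).

Step 6
Reactants: 15 [(2S,5S)-5-bromo-2,6,6-trimethyloxan-2-yl]methanol
Product: 16 (2S,5S)-5-bromo-2,6,6-trimethyloxane-2-carbaldehyde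
Conditions: Dess–Martin periodinane, NaHCO3, CH2Cl2, 0 °C to rt
Reagents that add atoms: none
Why: Dess–Martin oxidation under buffered, non-basic conditions gives the aldehyde, which cannot epimerise because C7 bears no hydrogen.

Step 7
Reactants: 1 (S)-linalool; 17 tert-butyldimethylsilyl trifluoromethanesulfonate
Product: 18 tert-butyl{[(3S)-3,7-dimethylocta-1,6-dien-3-yl]oxy}dimethylsilane
Conditions: t-BuMe2SiOSO2CF3, 2,6-lutidine, CH2Cl2, 0 °C
Reagents that add atoms: tert-butyldimethylsilyl trifluoromethanesulfonate, CC(C)(C)[Si](C)(C)OS(=O)(=O)C(F)(F)F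
Why: A silyl triflate with 2,6-lutidine is the standard way to silylate a hindered tertiary allylic alcohol, and the bulky silyl ether is chosen because its oxygen is a poor neighbouring group in step 13 (silyl ether protection).

Step 8
Reactants: 18 tert-butyl{[(3S)-3,7-dimethylocta-1,6-dien-3-yl]oxy}dimethylsilane; 5 ozone
Product: 20 (4S)-4-[(tert-butyldimethylsilyl)oxy]-4-methylhex-5-enal, via ozonide 19 (not isolated)
Conditions: O3 (1 equiv, Sudan Red 7B end point), CH2Cl2, −78 °C; then PPh3, −78 °C to rt
Reagents that add atoms: ozone, [O-][O+]=O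
Why: Ozone attacks the trisubstituted alkene much faster than the vinyl group, which is monosubstituted and flanked by the silyloxy-bearing quaternary carbon, so titration to the indicator end point should cleave only C6=C7 (chemoselective ozonolysis with reductive work-up).

Step 9
Reactants: 20 (4S)-4-[(tert-butyldimethylsilyl)oxy]-4-methylhex-5-enal; 17 tert-butyldimethylsilyl trifluoromethanesulfonate
Product: 21 (4S)-1,4-bis[(tert-butyldimethylsilyl)oxy]-4-methylhexa-1,5-diene (E/Z mixture at C1=C2)
Conditions: t-BuMe2SiOSO2CF3, Et3N, CH2Cl2, 0 °C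
Reagents that add atoms: tert-butyldimethylsilyl trifluoromethanesulfonate, CC(C)(C)[Si](C)(C)OS(=O)(=O)C(F)(F)F
Why: Soft enolisation with the silyl triflate and triethylamine turns the aldehyde into its silyl enol ether (either alkene geometry serves), which marks the C5–C6 bond for cleavage.

Step 10
Reactants: 21 (4S)-1,4-bis[(tert-butyldimethylsilyl)oxy]-4-methylhexa-1,5-diene; 5 ozone
Product: 24 (3S)-3-[(tert-butyldimethylsilyl)oxy]-3-methylpent-4-en-1-ol, via ozonide 22 (not isolated), via aldehyde 23 (not isolated)
Conditions: O3 (1 equiv, Sudan Red 7B end point), CH2Cl2, −78 °C; then NaBH4, MeOH, −78 to 0 °C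
Reagents that add atoms: ozone, [O-][O+]=O
Why: The silyl enol ether is by far the most electron-rich alkene, so ozonolysis should excise C6 as a formate, and in-situ NaBH4 reduction converts the elimination-prone β-silyloxy aldehyde at once into the primary alcohol (ozonolysis–reduction as a one-carbon degradation).

Step 11
Reactants: 24 (3S)-3-[(tert-butyldimethylsilyl)oxy]-3-methylpent-4-en-1-ol; 25 tetrabromomethane
Product: 27 tert-butyl{[(3S)-5-bromo-3-methylpent-1-en-3-yl]oxy}dimethylsilane, via oxyphosphonium bromide 26 (not isolated)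
Conditions: CBr4, PPh3, CH2Cl2, 0 °C
Reagents that add atoms: tetrabromomethane, BrC(Br)(Br)Br
Why: Appel bromination of the unhindered primary alcohol proceeds by SN2 attack of bromide on the oxyphosphonium salt under neutral conditions that the tertiary allylic silyl ether tolerates.

Step 12
Reactants: 16 (2S,5S)-5-bromo-2,6,6-trimethyloxane-2-carbaldehyde; 27 tert-butyl{[(3S)-5-bromo-3-methylpent-1-en-3-yl]oxy}dimethylsilane
Product: 29 (1S,4S)-1-[(2S,5S)-5-bromo-2,6,6-trimethyloxan-2-yl]-4-[(tert-butyldimethylsilyl)oxy]-4-methylhex-5-en-1-ol, via Grignard reagent 28 (not isolated)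
Conditions: 27, Mg, Et2O, reflux; then 16, MgBr2·OEt2, CH2Cl2, −78 °C; aq. NH4Cl
Reagents that add atoms: none
Why: Addition of the Grignard reagent in a non-coordinating medium containing MgBr2 should pass through the five-membered chelate that ties the carbonyl oxygen to the ring oxygen, so that the nucleophile enters from the face of the C7 methyl group and not of the ring methylene and gives the (6S) carbinol (Cram chelate control), while the aldehyde has no α-hydrogen and the C10 bromide is inert at −78 °C.

Step 13
Reactants: 29 (1S,4S)-1-[(2S,5S)-5-bromo-2,6,6-trimethyloxan-2-yl]-4-[(tert-butyldimethylsilyl)oxy]-4-methylhex-5-en-1-ol; 25 tetrabromomethane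
Product: 31 tert-butyl{[(3S,6R)-6-bromo-6-[(2S,5S)-5-bromo-2,6,6-trimethyloxan-2-yl]-3-methylhex-1-en-3-yl]oxy}dimethylsilane, via oxyphosphonium bromide 30 (not isolated)
Conditions: CBr4, P(n-C8H17)3, toluene, 70 °C
Reagents that add atoms: tetrabromomethane, BrC(Br)(Br)Br
Why: Appel-type bromination with a trialkylphosphine, a combination established for hindered carbinols next to cyclic ether carbons, should replace the oxyphosphonium group by bromide with inversion (SN2), turning (6S)-OH into (6R)-Br, and the non-ionising solvent together with the poorly donating bulky silyl ether keeps oxygen participation down.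

Step 14
Reactants: 31 tert-butyl{[(3S,6R)-6-bromo-6-[(2S,5S)-5-bromo-2,6,6-trimethyloxan-2-yl]-3-methylhex-1-en-3-yl]oxy}dimethylsilane
Product: 32 (3S,6R)-6-bromo-6-[(2S,5S)-5-bromo-2,6,6-trimethyloxan-2-yl]-3-methylhex-1-en-3-ol
Conditions: HF·pyridine, pyridine, THF, 0 °C to rt
Reagents that add atoms: none
Why: Buffered HF·pyridine cleaves the tertiary silyl ether by fluoride attack at silicon under non-basic conditions that spare both secondary bromides and the tertiary allylic alcohol (desilylation).

Compound list
1 | (S)-linalool, (3S)-3,7-dimethylocta-1,6-dien-3-ol | C=C[C@@](C)(O)CCC=C(C)C | starting material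
2 | potassium peroxymonosulfate, KHSO5 (active salt of Oxone) | [K+].[O-]S(=O)(=O)OO | starting material
3 | (3S,6S)-6,7-epoxylinalool, (3S)-5-[(2S)-3,3-dimethyloxiran-2-yl]-3-methylpent-1-en-3-ol | C=C[C@@](C)(O)CC[C@@H]1OC1(C)C | intermediate
4 | cis-furanoid linalool oxide, 2-[(2R,5S)-5-ethenyl-5-methyloxolan-2-yl]propan-2-ol | C=C[C@]1(C)CC[C@H](C(C)(C)O)O1 | intermediate
5 | ozone | [O-][O+]=O | starting material
6 | 2-[(2R,5S)-5-methyl-5-(1,2,4-trioxolan-3-yl)oxolan-2-yl]propan-2-ol (ozonide, both configurations at the trioxolane carbon) | O1OC(OC1)[C@]2(C)CC[C@H](C(C)(C)O)O2 | intermediate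
7 | (2S,5R)-5-(2-hydroxypropan-2-yl)-2-methyloxolane-2-carbaldehyde | O=C[C@]1(C)CC[C@H](C(C)(C)O)O1 | intermediate
8 | [(2S,5R)-5-(2-hydroxypropan-2-yl)-2-methyloxolan-2-yl]methanol | OC[C@]1(C)CC[C@H](C(C)(C)O)O1 | intermediate
9 | pivaloyl chloride (2,2-dimethylpropanoyl chloride) | CC(C)(C)C(=O)Cl | starting material
10 | [(2S,5R)-5-(2-hydroxypropan-2-yl)-2-methyloxolan-2-yl]methyl 2,2-dimethylpropanoate | CC(C)(C)C(=O)OC[C@]1(C)CC[C@H](C(C)(C)O)O1 | intermediate
11 | tetrabutylammonium bromide | CCCC[N+](CCCC)(CCCC)CCCC.[Br-] | starting material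
12 | [(2S,5R)-2-methyl-5-{2-[(trifluoromethanesulfonyl)oxy]propan-2-yl}oxolan-2-yl]methyl 2,2-dimethylpropanoate | CC(C)(C)C(=O)OC[C@]1(C)CC[C@H](C(C)(C)OS(=O)(=O)C(F)(F)F)O1 | intermediate
13 | (2S,5R)-2-{[(2,2-dimethylpropanoyl)oxy]methyl}-2,6,6-trimethyl-1-oxoniabicyclo[3.1.0]hexane trifluoromethanesulfonate | CC(C)(C)C(=O)OC[C@]1(C)CC[C@@H]2C(C)(C)[O+]12.[O-]S(=O)(=O)C(F)(F)F | intermediate
14 | [(2S,5S)-5-bromo-2,6,6-trimethyloxan-2-yl]methyl 2,2-dimethylpropanoate | CC(C)(C)C(=O)OC[C@]1(C)CC[C@H](Br)C(C)(C)O1 | intermediate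
15 | [(2S,5S)-5-bromo-2,6,6-trimethyloxan-2-yl]methanol | OC[C@]1(C)CC[C@H](Br)C(C)(C)O1 | intermediate
16 | (2S,5S)-5-bromo-2,6,6-trimethyloxane-2-carbaldehyde | O=C[C@]1(C)CC[C@H](Br)C(C)(C)O1 | intermediate
17 | tert-butyldimethylsilyl trifluoromethanesulfonate | CC(C)(C)[Si](C)(C)OS(=O)(=O)C(F)(F)F | starting material
18 | tert-butyl{[(3S)-3,7-dimethylocta-1,6-dien-3-yl]oxy}dimethylsilane | C=C[C@@](C)(O[Si](C)(C)C(C)(C)C)CCC=C(C)C | intermediate
19 | tert-butyl{[(3S)-5-(5,5-dimethyl-1,2,4-trioxolan-3-yl)-3-methylpent-1-en-3-yl]oxy}dimethylsilane (ozonide, both configurations at the trioxolane carbon) | C=C[C@@](C)(O[Si](C)(C)C(C)(C)C)CCC1OOC(C)(C)O1 | intermediate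
20 | (4S)-4-[(tert-butyldimethylsilyl)oxy]-4-methylhex-5-enal | C=C[C@@](C)(O[Si](C)(C)C(C)(C)C)CCC=O | intermediate
21 | (4S)-1,4-bis[(tert-butyldimethylsilyl)oxy]-4-methylhexa-1,5-diene (E/Z mixture) | C=C[C@@](C)(O[Si](C)(C)C(C)(C)C)CC=CO[Si](C)(C)C(C)(C)C | intermediate
22 | tert-butyl{[(3S)-4-{5-[(tert-butyldimethylsilyl)oxy]-1,2,4-trioxolan-3-yl}-3-methylbut-1-en-3-yl]oxy}dimethylsilane (ozonide, stereoisomer mixture in the trioxolane) | C=C[C@@](C)(O[Si](C)(C)C(C)(C)C)CC1OOC(O[Si](C)(C)C(C)(C)C)O1 | intermediate
23 | (3S)-3-[(tert-butyldimethylsilyl)oxy]-3-methylpent-4-enal | C=C[C@@](C)(O[Si](C)(C)C(C)(C)C)CC=O | intermediate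
24 | (3S)-3-[(tert-butyldimethylsilyl)oxy]-3-methylpent-4-en-1-ol | C=C[C@@](C)(O[Si](C)(C)C(C)(C)C)CCO | intermediate
25 | tetrabromomethane | BrC(Br)(Br)Br | starting material
26 | {[(3S)-3-[(tert-butyldimethylsilyl)oxy]-3-methylpent-4-en-1-yl]oxy}triphenylphosphonium bromide | C=C[C@@](C)(O[Si](C)(C)C(C)(C)C)CCO[P+](c1ccccc1)(c1ccccc1)c1ccccc1.[Br-] | intermediate
27 | tert-butyl{[(3S)-5-bromo-3-methylpent-1-en-3-yl]oxy}dimethylsilane | C=C[C@@](C)(O[Si](C)(C)C(C)(C)C)CCBr | intermediate
28 | {(3S)-3-[(tert-butyldimethylsilyl)oxy]-3-methylpent-4-en-1-yl}magnesium bromide | C=C[C@@](C)(O[Si](C)(C)C(C)(C)C)CC[Mg]Br | intermediate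
29 | (1S,4S)-1-[(2S,5S)-5-bromo-2,6,6-trimethyloxan-2-yl]-4-[(tert-butyldimethylsilyl)oxy]-4-methylhex-5-en-1-ol | C=C[C@@](C)(O[Si](C)(C)C(C)(C)C)CC[C@H](O)[C@]1(C)CC[C@H](Br)C(C)(C)O1 | intermediate
30 | {[(1S,4S)-1-[(2S,5S)-5-bromo-2,6,6-trimethyloxan-2-yl]-4-[(tert-butyldimethylsilyl)oxy]-4-methylhex-5-en-1-yl]oxy}trioctylphosphonium bromide | C=C[C@@](C)(O[Si](C)(C)C(C)(C)C)CC[C@H](O[P+](CCCCCCCC)(CCCCCCCC)CCCCCCCC)[C@]1(C)CC[C@H](Br)C(C)(C)O1.[Br-] | intermediate
31 | tert-butyl{[(3S,6R)-6-bromo-6-[(2S,5S)-5-bromo-2,6,6-trimethyloxan-2-yl]-3-methylhex-1-en-3-yl]oxy}dimethylsilane | C=C[C@@](C)(O[Si](C)(C)C(C)(C)C)CC[C@@H](Br)[C@]1(C)CC[C@H](Br)C(C)(C)O1 | intermediate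
32 | (3S,6R)-6-bromo-6-[(2S,5S)-5-bromo-2,6,6-trimethyloxan-2-yl]-3-methylhex-1-en-3-ol | C=C[C@@](C)(O)CC[C@@H](Br)[C@]1(C)CC[C@H](Br)C(C)(C)O1 | target

Total step count: 14.
Longest linear sequence: 9 steps (steps 1–6, then 12–14, from 1). The side-chain branch (steps 7–11) has 5 steps.

Steps most likely to fail

Step 4 (bears the label). What may go wrong: after ionisation at C11 the oxonium ion may lose a proton (E1 to an isopropenyl oxolane) faster than bromide opens it, or bromide may be captured at tertiary C11 without the material funnelling on to the secondary C10 bromide. The fallback uses known chemistry, a bromoetherification followed by ozonolysis; it sets out from 1 and comes back to the route at 16. Treatment of 1 with 2,4,4,6-tetrabromocyclohexa-2,5-dien-1-one in MeNO2 at 0 °C should close the oxane directly by 6-endo attack of the tertiary hydroxyl on the bromonium ion of the trisubstituted alkene, giving (3S,6S)-3-bromo-6-ethenyl-2,2,6-trimethyloxane F1. No facial control over bromonium formation is expected, so F1 has to be separated by chromatography from its C3 epimer and from 5-exo oxolane isomers. Ozonolysis of the vinyl group (O3, CH2Cl2, −78 °C) through the ozonide (3S,6S)-3-bromo-2,2,6-trimethyl-6-(1,2,4-trioxolan-3-yl)oxane F2 and PPh3 work-up then gives aldehyde 16.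

Step 13. What may go wrong: backside displacement at the C6 carbinol is slow because it is flanked by the fully substituted C7, so elimination towards C5, participation of the ring oxygen (net retention or enlargement to an oxepane) or attack by the C3 silyloxy oxygen (oxolane formation with loss of the silyl group) may compete. The fallback separates activation from displacement through an isolated sulfonate instead of an oxyphosphonium salt made and consumed in one pot; it sets out from 29 and comes back at 31. Chloromethanesulfonyl chloride and pyridine in CH2Cl2 at 0 °C should give (1S,4S)-1-[(2S,5S)-5-bromo-2,6,6-trimethyloxan-2-yl]-4-[(tert-butyldimethylsilyl)oxy]-4-methylhex-5-en-1-yl chloromethanesulfonate F3, a leaving group used for hindered secondary carbinols that is still stable enough to purify. LiBr in THF at rt to 50 °C then displaces it with inversion to give 31.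

Step 12. What may go wrong: poor facial selectivity, because the ring oxygen sits between two fully substituted carbons and may chelate magnesium only weakly, so that non-chelated attack from the other face competes. The fallback replaces substrate control by reagent control; it sets out from 29 obtained as a mixture of C6 epimers and comes back at 29 as the single (6S) epimer. Dess–Martin oxidation (NaHCO3, CH2Cl2) gives (4S)-1-[(2S,5S)-5-bromo-2,6,6-trimethyloxan-2-yl]-4-[(tert-butyldimethylsilyl)oxy]-4-methylhex-5-en-1-one F4. Corey–Bakshi–Shibata reduction follows, with catecholborane and (R)-1-methyl-3,3-diphenyltetrahydro-1H,3H-pyrrolo[1,2-c][1,3,2]oxazaborole (0.2 equiv) in toluene at −78 °C. The quaternary C7 acts as the large ketone substituent, and catecholborane should leave the vinyl group alone at this temperature, so the reduction should return the (6S) alcohol 29.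

Further compounds
F1 | step 4 | (3S,6S)-3-bromo-6-ethenyl-2,2,6-trimethyloxane | C=C[C@]1(C)CC[C@H](Br)C(C)(C)O1
F2 | step 4 | (3S,6S)-3-bromo-2,2,6-trimethyl-6-(1,2,4-trioxolan-3-yl)oxane (ozonide, both configurations at the trioxolane carbon) | O1OC(OC1)[C@]2(C)CC[C@H](Br)C(C)(C)O2
F3 | step 13 | (1S,4S)-1-[(2S,5S)-5-bromo-2,6,6-trimethyloxan-2-yl]-4-[(tert-butyldimethylsilyl)oxy]-4-methylhex-5-en-1-yl chloromethanesulfonate | C=C[C@@](C)(O[Si](C)(C)C(C)(C)C)CC[C@H](OS(=O)(=O)CCl)[C@]1(C)CC[C@H](Br)C(C)(C)O1
F4 | step 12 | (4S)-1-[(2S,5S)-5-bromo-2,6,6-trimethyloxan-2-yl]-4-[(tert-butyldimethylsilyl)oxy]-4-methylhex-5-en-1-one | C=C[C@@](C)(O[Si](C)(C)C(C)(C)C)CCC(=O)[C@]1(C)CC[C@H](Br)C(C)(C)O1
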